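**Retrosynthetic overview**
- The target is (S)-16-methyloctadecyl 2,3-dihydroxybenzoate. No ring is formed in the route; the only ring, the benzene ring, is bought with the acid.
- The O–CH2–CH2 bond (C1–C2 of the alkyl chain) is made by a Ni–H catalysed anti-Markovnikov hydroalkylation of the terminal alkene (S)-15-methylheptadec-1-ene with iodomethyl 2,3-bis(benzyloxy)benzoate.
- Enabling feature: C1 is a CH2 on the ester oxygen, so a halide there gives an α-acyloxy-stabilised primary radical with no β-hydrogen. C2 and C3 are unbranched CH2 groups, so a C2=C3 terminal alkene gives a primary alkylnickel. The only stereocentre (C16) lies 13 carbons away.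
- The alkene comes from two Cu-catalysed sp3–sp3 Grignard couplings: allyl onto 1,10-dibromodecane, then the chiral-pool (S)-2-methylbutyl unit, which brings C16.
- The electrophile comes from 2,3-bis(benzyloxy)benzoic acid via the chloromethyl and iodomethyl esters; hydrogenolysis of the benzyl ethers ends the route.

Key step: step 6

Remark: 2,3-bis(benzyloxy)benzoic acid is taken as commercial. The descriptor at C16 stays S throughout, because the CH2Br or long-chain arm always outranks ethyl, which outranks methyl.

**Step 1**
Reactants: 1 allylmagnesium bromide (solution in Et2O); 2 1,10-dibromodecane (3 equiv)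
Product: 3 13-bromotridec-1-ene
Conditions: Li2CuCl4 (3 mol %), THF, −20 °C to rt; excess 2 recovered by distillation
Reagents that add atoms: none
Why: Cu-catalysed (Kochi-type) sp3–sp3 coupling of a Grignard reagent with a primary bromide; the excess of dibromide should hold the reaction at mono-allylation.

**Step 2**
Reactants: 4 (S)-1-bromo-2-methylbutane
Product: 5 (S)-2-methylbutylmagnesium bromide (THF solution, used directly)
Conditions: Mg turnings, I2 (crystal), THF, rt to 40 °C
Reagents that add atoms: magnesium, [Mg]
Why: Grignard formation by Mg insertion into a primary C–Br bond; the stereocentre is β to the metal and is not touched.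

**Step 3**
Reactants: 5 (S)-2-methylbutylmagnesium bromide (1.3 equiv); 3 13-bromotridec-1-ene
Product: 6 (S)-15-methylheptadec-1-ene
Conditions: Li2CuCl4 (3 mol %), THF/NMP, −10 °C to rt
Reagents that add atoms: none
Why: Cu-catalysed sp3–sp3 Grignard cross-coupling with an unhindered primary bromide; the terminal alkene is inert and the C15 stereocentre is carried in unchanged from 4.

**Step 4**
Reactants: 7 2,3-bis(benzyloxy)benzoic acid
Product: 8 chloromethyl 2,3-bis(benzyloxy)benzoate
Conditions: ClCH2OSO2Cl (1.2 equiv), NaHCO3, Bu4NHSO4 (10 mol %), CH2Cl2/H2O, 0 °C to rt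
Reagents that add atoms: chloromethyl chlorosulfate, ClCOS(=O)(=O)Cl
Why: phase-transfer O-alkylation of the carboxylate, with chlorosulfate as the leaving group, is the standard entry to chloromethyl esters; benzyl ethers are inert.

**Step 5**
Reactants: 8 chloromethyl 2,3-bis(benzyloxy)benzoate
Product: 9 iodomethyl 2,3-bis(benzyloxy)benzoate
Conditions: NaI (2 equiv), acetone, rt, dark; filtered and used without storage
Reagents that add atoms: sodium iodide, [Na+].[I-]
Why: Finkelstein exchange at the activated α-acyloxy CH2–Cl, driven by precipitation of NaCl.

**Step 6**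
Reactants: 6 (S)-15-methylheptadec-1-ene; 9 iodomethyl 2,3-bis(benzyloxy)benzoate (1.5 equiv)
Product: 10 (S)-16-methyloctadecyl 2,3-bis(benzyloxy)benzoate
Conditions: NiBr2·glyme (10 mol %), 2,2′-(propane-2,2-diyl)bis(4-phenyl-4,5-dihydrooxazole) (12 mol %, either enantiomer), (EtO)2MeSiH (2.5 equiv), KF (3 equiv), DMA/THF, 0 °C to rt
Reagents that add atoms: none
Why: A nickel hydride formed from the Ni halide, silane and fluoride should insert the terminal C=C of 6 anti-Markovnikov to give a primary alkylnickel; iodine abstraction from 9 gives the acyloxymethyl radical, which is captured at nickel, and C(sp3)–C(sp3) reductive elimination forms the O–CH2–CH2 bond. The closest known reaction type is the Ni–H catalysed anti-Markovnikov hydroalkylation of unactivated terminal olefins with primary alkyl iodides and with 1-haloalkyl carboxylates. No ring is closed and no stereocentre is created, since both carbons joined are CH2; ligand chirality is therefore irrelevant, and C16 is too remote to be reached by any reversible Ni–H walking. The step needs linear regioselectivity, which the monosubstituted alkene and a bis(oxazoline) ligand that disfavours chain walking should secure. It also needs cross-coupling to beat hydrodehalogenation of 9, which the excess of 9 and the radical-stabilising acyloxy group should help. The benzyl ethers keep the catechol from being silylated or O-alkylated by 9, and the ester is stable to the silane at room temperature.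

**Step 7**
Reactants: 10 (S)-16-methyloctadecyl 2,3-bis(benzyloxy)benzoate
Product: 11 Gentiside F, (S)-16-methyloctadecyl 2,3-dihydroxybenzoate
Conditions: H2 (1 atm), 10% Pd/C, EtOAc, rt
Reagents that add atoms: none
Why: hydrogenolysis of the two aryl benzyl ethers; the non-benzylic alkyl ester and the saturated chain with its stereocentre are inert.

**Compound list**
1 | allylmagnesium bromide | C=CC[Mg]Br | starting material
2 | 1,10-dibromodecane | BrCCCCCCCCCCBr | starting material
3 | 13-bromotridec-1-ene | C=CCCCCCCCCCCCBr | intermediate
4 | (S)-1-bromo-2-methylbutane | CC[C@H](C)CBr | starting material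
5 | (S)-2-methylbutylmagnesium bromide | CC[C@H](C)C[Mg]Br | intermediate
6 | (S)-15-methylheptadec-1-ene | CC[C@H](C)CCCCCCCCCCCCC=C | intermediate
7 | 2,3-bis(benzyloxy)benzoic acid | OC(=O)c1cccc(OCc2ccccc2)c1OCc1ccccc1 | starting material
8 | chloromethyl 2,3-bis(benzyloxy)benzoate | ClCOC(=O)c1cccc(OCc2ccccc2)c1OCc1ccccc1 | intermediate
9 | iodomethyl 2,3-bis(benzyloxy)benzoate | ICOC(=O)c1cccc(OCc2ccccc2)c1OCc1ccccc1 | intermediate
10 | (S)-16-methyloctadecyl 2,3-bis(benzyloxy)benzoate | CC[C@H](C)CCCCCCCCCCCCCCCOC(=O)c1cccc(OCc2ccccc2)c1OCc1ccccc1 | intermediate
11 | Gentiside F, (S)-16-methyloctadecyl 2,3-dihydroxybenzoate | CC[C@H](C)CCCCCCCCCCCCCCCOC(=O)c1cccc(O)c1O | target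

**Total step count:** 7
**Longest linear sequence:** 4 steps (steps 1, 3, 6, 7; equally 2, 3, 6, 7 or 4, 5, 6, 7)

**Steps most likely to fail**

1. Step 6. Hydrodehalogenation of the iodomethyl ester may outrun radical capture at nickel, and Ni–H chain walking may erode the linear regioselectivity. The fallback sets out from 6 and makes the same C–C bond by linear-selective hydroformylation (Rh(acac)(CO)2/Xantphos, CO/H2, toluene, 80 °C), which should give (S)-16-methyloctadecanal F1. Reduction with NaBH4 in MeOH/THF should give (S)-16-methyloctadecan-1-ol F2. Carbodiimide esterification of F2 with acid 7 (EDC·HCl, DMAP, CH2Cl2) comes back to the route at 10.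

2. Step 1. Allylation at both ends of the dibromide, and poor separation of mono-coupled product from excess dibromide, may leave little pure 3. The fallback does not set out from a numbered compound but replaces 1 and 2 with commercial 11-bromoundec-1-ene (C=CCCCCCCCCCBr). Mg in THF should give undec-10-enylmagnesium bromide F3. Cu-catalysed opening of oxirane (cat. CuI, THF, −30 °C, then dilute HCl) should give tridec-12-en-1-ol F4. An Appel reaction on F4 (CBr4, PPh3, CH2Cl2) comes back to the route at 3.

3. Step 5. Light-induced and hydrolytic decomposition of the iodomethyl ester during isolation may deliver degraded electrophile to the key step. The fallback sets out from 7. Oxalyl bromide with cat. DMF in CH2Cl2 should give 2,3-bis(benzyloxy)benzoyl bromide F5. Insertion of paraformaldehyde with cat. ZnBr2 (CH2Cl2, 0 °C) should give bromomethyl 2,3-bis(benzyloxy)benzoate F6. F6 is used crude with 6 under the step 6 conditions, so the fallback comes back to the route at 10.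

**Further compounds**
F1 | step 6 | (S)-16-methyloctadecanal | CC[C@H](C)CCCCCCCCCCCCCCC=O
F2 | step 6 | (S)-16-methyloctadecan-1-ol | CC[C@H](C)CCCCCCCCCCCCCCCO
F3 | step 1 | undec-10-enylmagnesium bromide | C=CCCCCCCCCC[Mg]Br
F4 | step 1 | tridec-12-en-1-ol | C=CCCCCCCCCCCCO
F5 | step 5 | 2,3-bis(benzyloxy)benzoyl bromide | BrC(=O)c1cccc(OCc2ccccc2)c1OCc1ccccc1
F6 | step 5 | bromomethyl 2,3-bis(benzyloxy)benzoate | BrCOC(=O)c1cccc(OCc2ccccc2)c1OCc1ccccc1
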